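The equivalent, one partner per substrate charged, is the unit of this reckoning. Taken by their names, the single product carries one equivalent, the bis adduct two and the triple product 3, and a reading of substrate counts its free form alone.

| flask | substrate | partner | remark | time |
|---|---|---|---|---|
| south | 0.050 M | 0.15 M | run made earlier |  |
| south-east | 0.20 M | 0.15 M | run made earlier |  |
| south-west | 0.10 M | 0.30 M | run made earlier |  |
| flask | 0.10 M | 0.150 M |  | 3.0 h |

- south (time / h: substrate / %, single product / %): 0.200: 65.2, 11.9; 0.667: 19.6, 13.1; 1.00: 6.7, 9.1; 1.50: 2.4, 5.1; 2.50: 1.1, 2.3
- south-east (time / h: substrate / %, single product / %): 0.500: 41.2, 15.3; 1.00: 20.1, 14.3; 1.33: 12.7, 11.6; 2.00: 6.7, 11.3; 2.50: 4.3, 10.0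
- south-west (time / h: substrate / %, single product / %): 0.200: 39.9, 16.1; 0.333: 18.0, 13.1; 0.667: 1.9, 5.9; 1.33: 1.3, 0.9; 2.50: 1.0, 0.1

(each reading ± 0.5 percentage points)

- a reading of substrate is of its free form alone

- amount of substrate at 3.0 h, in percent of the substrate charged
- amount of single product at 3.0 h, in percent of the substrate charged
- amount of bis adduct at 3.0 h, in percent of the substrate charged
- amount of triple product at 3.0 h, in percent of the substrate charged

Each substrate standing as bis adduct, triple product or anything built further costs at least two equivalents. With c_A and c_B the charged substrate and partner, the flask's charge therefore bounds those forms together: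

C = c_B / (2 c_A) = 75.0 %, the partner ceiling, a stoichiometric limit.

Whatever lies above the ceiling must sit elsewhere. With A and M the percentages of free substrate and single product, the floor on that unseen share is:

F = 100% − A − M − C

The south-east run tests this. Its ceiling is 37.5 %, and its last readings, 4.3 % substrate and 10.0 % single product, give F = 48.2 %. Substrate is thus held in some form not yet counted.

For the flask, the south run's last readings, 1.1 % and 2.3 %, serve as stand-ins for A and M, so the value of F below is an estimate and not a bound:

F = 21.6 %

This reckoning commits to bis adduct plus triple product at or below C, and it gives no split between them.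

The forecast gives 1.5 % substrate, 4 % single product, 55 % bis adduct and 39.5 % triple product, and says: “Bis and triple products are not measured, so only their sum (about 94%) is constrained.” Its last two add to 94.5 %, more than C, and there the two reckonings differ.

The flask gives 0.900 % substrate, 1.86 % single product, 22.5 % bis adduct and 2.82 % triple product.

    substrate + partner → single product + by-product (k = 0.110 M⁻¹ min⁻¹)
    partner + single product → bis adduct + by-product (k = 0.260 M⁻¹ min⁻¹)
    partner + bis adduct → triple product + by-product (k = 0.0450 M⁻¹ min⁻¹)
    partner + triple product → tetra adduct + by-product (k = 0.360 M⁻¹ min⁻¹)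
    substrate + by-product ⇌ idle adduct, settled at all times (K = 2600 M⁻¹)
    partner → decomposition product (k = 7.00 × 10⁻⁵ min⁻¹)
    crystals ⇌ by-product, rate k7*(cs7 - [by-product]) while solid is left; crystals form when [by-product] > cs7 (solubility = 0.0780 M, k = 1.50 min⁻¹)

At 3.00 h the flask's bis adduct, triple product and tetra adduct total 34.0 %, less than C, and its idle adduct, at 63.2 %, stands above F. The neighbour flask with 0.060 M of partner has C = 30.0 %. Its 22.3 % substrate and 14.6 % single product at 3.00 h give F = 33.1 %, and its idle adduct stands above that, at 47.3 %.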